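(Its constants were drawn at random within sensible limits; the flask was simulated.)

A single ratio of charges opens the reckoning for this flask.

    reagent + catalyst + right-handed substrate → catalyst + right-handed product (k1 = 0.587 M⁻² s⁻¹)
    reagent + catalyst + left-handed substrate → catalyst + left-handed product (k2 = 1.18 M⁻² s⁻¹)
    2 reagent → self-condensation product (k3 = 4.74 × 10⁻⁴ M⁻¹ s⁻¹)

left-handed substrate 0.053 M; reagent 0.800 equiv; catalyst 15 mol%; right-handed substrate 0.053 M; time 5.0 d

- catalyst is single-handed; left-handed substrate and right-handed substrate are mirror images of each other, charged as a racemate, each of them at the stated concentration
- a doubled species enters its step squared and goes two at a time
- run time (flask): 5.0 d

- how much of the left-handed substrate and right-handed substrate together has reacted by 5.0 d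
- how much left-handed product there is at 5.0 d, in percent of the left-handed substrate and right-handed substrate together charged
- how much right-handed substrate there is at 5.0 d, in percent of the left-handed substrate and right-handed substrate together charged

**Reagent budget.** Each turn of either resolution step takes one reagent and one substrate. So in this flask the reagent charged over both substrates charged, 40.0%, is the reagent budget: the share of the racemate that the reagent can turn over, which makes reagent the limiting reagent. Its equivalents are counted on the left-handed substrate, as stated. Reagent's half-life by the left-handed step alone, the other concentrations as charged, is 0.39 h, much shorter than 5.0 d, so this reckoning reads the conversion straight off the budget.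

**One number enough?** Rate ratios, free of time, test it. At the start, self-condensation uses reagent at 5.40% of the rate of the resolution steps, so the budget stands, slightly high. It does not give the split. Reagent and catalyst cancel between the two substrate rates, leaving the selectivity factor 2.01. The left-handed fraction remaining is therefore the right-handed fraction raised to that power, here nearly its square. Spending the whole budget with the square in place of that power leaves 70.4% of the right-handed substrate charged. The reckoned answers are right-handed substrate 35.2% and left-handed product 25.2% of both substrates charged.

**The forecast.** It gives conversion 76.9%, left-handed product 44.1% and right-handed substrate 17.3%, having taken the equivalents “relative to total substrate”; this reckoning counts them on the left-handed substrate, and there the two part.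

**The flask.** The simulation gives conversion 38.8%, left-handed product 24.5% and right-handed substrate 35.8%. At 5.00 d the flask holds 0% of its reagent charge against 72% of its right-handed substrate. The flask's conversion lies 1.2 percentage points under its budget. The neighbour charged with 1.40 equiv of reagent has a budget of 70.0% and reaches a conversion of 65.7%.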